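The target is cut at the C1–C2 bond next to the furan, where C1 is the acetoxy-bearing carbon on position 3 of the furan ring. The run C1–C2H2–C3H=C4(CH3) is what results when a 3-furoyl group and a hydrogen add 1,4 across the CH2=CH–C(=CH2)– terminus of a β-farnesene-type diene: acyl on the vinyl CH2, hydrogen on the methylidene carbon. A cobalt-catalysed diene hydroacylation with furan-3-carbaldehyde therefore forms the C1–C2 bond, the C4 methyl and the E C3=C4 alkene in one operation. Its precursor is (E)-β-farnesene whose terminal E-methyl has been converted into the CH2–CO–isobutyl ketone. Catalyst-controlled reduction of the furyl ketone and acetylation finish the route.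

Key step: step 6

Remark: locants C1–C4 count from the acetoxy-bearing carbon of the target chain; commercial β-farnesene is assumed to be the pure (E)-isomer, which supplies one of the three E-alkenes directly.

Step 1
Reactants: 1 (E)-β-farnesene
Product: 3 (2E,6E)-2,6-dimethyl-10-methylidenedodeca-2,6,11-trien-1-ol, via β-sinensal 2 (not isolated)
Conditions: SeO2 (0.3 equiv), t-BuOOH (2 equiv), salicylic acid (cat.), CH2Cl2, 0 °C to rt, stopped at partial conversion; then NaBH4, MeOH, 0 °C; unreacted 1 recycled
Reagents that add atoms: selenium dioxide O=[Se]=O (catalytic oxygen carrier); tert-butyl hydroperoxide CC(C)(C)OO (stoichiometric oxygen source)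
Why: Catalytic SeO2 allylic oxidation (ene reaction followed by [2,3]-sigmatropic shift) should attack the electron-rich terminal trisubstituted alkene at its E-methyl group, as it does in myrcene and farnesyl substrates, giving the E-allylic alcohol, and the borohydride treatment returns the over-oxidised enal 2 to 3.

Step 2
Reactants: 3 (2E,6E)-2,6-dimethyl-10-methylidenedodeca-2,6,11-trien-1-ol
Product: 4 (2E,6E)-1-bromo-2,6-dimethyl-10-methylidenedodeca-2,6,11-triene
Conditions: PBr3 (0.4 equiv), pyridine (cat.), Et2O, −10 °C; used crude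
Reagents that add atoms: phosphorus tribromide BrP(Br)Br
Why: Bromination of a primary allylic alcohol through its phosphite ester is a standard SN2 displacement that is fast enough at low temperature to avoid allylic transposition and HBr addition to the diene.

Step 3
Reactants: 5 3-methylbutanal (isovaleraldehyde)
Product: 6 2-(2-methylpropyl)-1,3-dithiane
Conditions: HS(CH2)3SH (1.05 equiv), BF3·OEt2 (cat.), CH2Cl2, 0 °C to rt
Reagents that add atoms: propane-1,3-dithiol SCCCS
Why: Lewis acid-catalysed thioacetalisation of an unhindered aliphatic aldehyde is routine and supplies the acyl-anion equivalent of the isovaleryl group.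

Step 4
Reactants: 6 2-(2-methylpropyl)-1,3-dithiane; 4 (2E,6E)-1-bromo-2,6-dimethyl-10-methylidenedodeca-2,6,11-triene
Product: 8 2-[(2E,6E)-2,6-dimethyl-10-methylidenedodeca-2,6,11-trien-1-yl]-2-(2-methylpropyl)-1,3-dithiane, via 2-lithio-2-(2-methylpropyl)-1,3-dithiane 7 (not isolated)
Conditions: n-BuLi (1.05 equiv), THF, −30 °C, 2 h; then 4, −78 °C to 0 °C
Reagents that add atoms: none
Why: Corey–Seebach umpolung alkylation, in which the soft sulfur-stabilised carbanion displaces the primary allylic bromide by SN2 at the α-carbon, so the E-alkene geometry and the diene are not touched.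

Step 5
Reactants: 8 2-[(2E,6E)-2,6-dimethyl-10-methylidenedodeca-2,6,11-trien-1-yl]-2-(2-methylpropyl)-1,3-dithiane
Product: 9 (6E,10E)-2,6,10-trimethyl-14-methylidenehexadeca-6,10,15-trien-4-one
Conditions: MeI (excess), CaCO3, MeCN–H2O (9:1), 45 °C
Reagents that add atoms: water O
Why: Alkylative hydrolysis of the dithiane (S-methylation, ring opening, addition of water) runs under carbonate buffering without acid or strong base, so the β,γ-alkene should stay out of conjugation and the diene should survive.

Step 6
Reactants: 9 (6E,10E)-2,6,10-trimethyl-14-methylidenehexadeca-6,10,15-trien-4-one; 10 furan-3-carbaldehyde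
Product: 11 (3E,7E,11E)-1-(furan-3-yl)-4,8,12,16-tetramethylheptadeca-3,7,11-triene-1,14-dione
Conditions: CoI2 (10 mol %), 1,3-bis(diphenylphosphino)propane (dppp, 10 mol %), Mn powder (20 mol %), 10 (2 equiv), ClCH2CH2Cl, 60 °C; purification on AgNO3-impregnated silica
Reagents that add atoms: none
Why: Mn reduces CoI2/dppp to a monovalent cobalt bisphosphine that binds the s-cis diene of 9 in η4 fashion together with aldehyde 10 and undergoes oxidative cyclisation, joining the formyl carbon to the unsubstituted vinyl CH2 terminus to give an η3-allyl cobalt alkoxide; β-hydride elimination of the carbinol hydrogen then forms the furyl ketone and an allyl cobalt hydride, and C–H reductive elimination at the far allyl terminus (the former methylidene carbon) completes a 1,4-addition of the aldehyde C–H. The closest known reaction type is the cobalt–bisphosphine catalysed intermolecular 1,4-hydroacylation of acyclic 1,3-dienes with aromatic aldehydes, which gives aryl β,γ-unsaturated ketones of this kind. No ring is closed and no stereocentre is created; the only new stereochemical element is the C3=C4 alkene, whose E geometry (new methyl cis to C2) is inherited from the s-cis diene held on the metal. The step needs C–C bonding at the vinyl rather than the methylidene terminus, 1,4- rather than 1,2-delivery of hydrogen, and no reaction at the two trisubstituted alkenes or the dialkyl ketone: attack at the vinyl CH2 is the less hindered one and keeps the long alkyl branch on the central allyl carbon, aromatic aldehydes are known to favour 1,4-delivery in this chemistry, and isolated alkenes and ketones do not enter the oxidative cyclisation. The ligand (dppp against dcpe or dppf) is the handle for tuning regiochemistry, and minor regio- or Z-isomers should be separable on the silver-loaded silica.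

Step 7
Reactants: 11 (3E,7E,11E)-1-(furan-3-yl)-4,8,12,16-tetramethylheptadeca-3,7,11-triene-1,14-dione
Product: 12 (6E,10E,14E,17S)-17-(furan-3-yl)-17-hydroxy-2,6,10,14-tetramethylheptadeca-6,10,14-trien-4-one
Conditions: RuCl[(S,S)-TsDPEN](p-cymene) (2 mol %), HCO2H–Et3N (5:2), CH2Cl2, 0 °C to rt
Reagents that add atoms: none
Why: Noyori–Ikariya asymmetric transfer hydrogenation delivers hydride and proton through an outer-sphere six-membered transition state in which a CH–π contact between the p-cymene ligand and the furan ring selects the face, so the (S,S)-ligand should give the (S)-carbinol as it does with aryl alkyl ketones (same priority order OH > aryl > CH2R), while the dialkyl ketone and the alkenes are not substrates for this catalyst and the acidic 5:2 medium should keep the skipped alkenes in place.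

Step 8
Reactants: 12 (6E,10E,14E,17S)-17-(furan-3-yl)-17-hydroxy-2,6,10,14-tetramethylheptadeca-6,10,14-trien-4-one
Product: 13 (1S,3E,7E,11E)-1-(furan-3-yl)-4,8,12,16-tetramethyl-14-oxoheptadeca-3,7,11-trien-1-yl acetate (target CNP0150869.1)
Conditions: Ac2O, pyridine, DMAP (cat.), CH2Cl2, 0 °C, short reaction time
Reagents that add atoms: acetic anhydride CC(=O)OC(C)=O
Why: DMAP-catalysed O-acylation of the secondary alcohol breaks no bond at the carbinol carbon, so the (S) configuration is retained, and the brief, cold exposure to weak base should not move either β,γ-alkene.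

Compound list
1 | (E)-β-farnesene, (6E)-7,11-dimethyl-3-methylidenedodeca-1,6,10-triene | C=CC(=C)CC/C=C(\C)CCC=C(C)C | starting material
2 | β-sinensal, (2E,6E)-2,6-dimethyl-10-methylidenedodeca-2,6,11-trienal | C=CC(=C)CC/C=C(\C)CC/C=C(\C)C=O | intermediate (not isolated)
3 | (2E,6E)-2,6-dimethyl-10-methylidenedodeca-2,6,11-trien-1-ol | C=CC(=C)CC/C=C(\C)CC/C=C(\C)CO | intermediate
4 | (2E,6E)-1-bromo-2,6-dimethyl-10-methylidenedodeca-2,6,11-triene | C=CC(=C)CC/C=C(\C)CC/C=C(\C)CBr | intermediate
5 | 3-methylbutanal (isovaleraldehyde) | CC(C)CC=O | starting material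
6 | 2-(2-methylpropyl)-1,3-dithiane | CC(C)CC1SCCCS1 | intermediate
7 | 2-lithio-2-(2-methylpropyl)-1,3-dithiane | [Li]C1(CC(C)C)SCCCS1 | intermediate (not isolated)
8 | 2-[(2E,6E)-2,6-dimethyl-10-methylidenedodeca-2,6,11-trien-1-yl]-2-(2-methylpropyl)-1,3-dithiane | C=CC(=C)CC/C=C(\C)CC/C=C(\C)CC1(CC(C)C)SCCCS1 | intermediate
9 | (6E,10E)-2,6,10-trimethyl-14-methylidenehexadeca-6,10,15-trien-4-one | C=CC(=C)CC/C=C(\C)CC/C=C(\C)CC(=O)CC(C)C | intermediate
10 | furan-3-carbaldehyde | O=Cc1ccoc1 | starting material
11 | (3E,7E,11E)-1-(furan-3-yl)-4,8,12,16-tetramethylheptadeca-3,7,11-triene-1,14-dione | O=C(C/C=C(\C)CC/C=C(\C)CC/C=C(\C)CC(=O)CC(C)C)c1ccoc1 | intermediate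
12 | (6E,10E,14E,17S)-17-(furan-3-yl)-17-hydroxy-2,6,10,14-tetramethylheptadeca-6,10,14-trien-4-one | O[C@@H](C/C=C(\C)CC/C=C(\C)CC/C=C(\C)CC(=O)CC(C)C)c1ccoc1 | intermediate
13 | (1S,3E,7E,11E)-1-(furan-3-yl)-4,8,12,16-tetramethyl-14-oxoheptadeca-3,7,11-trien-1-yl acetate | CC(=O)O[C@@H](C/C=C(\C)CC/C=C(\C)CC/C=C(\C)CC(=O)CC(C)C)c1ccoc1 | target

Total step count: 8 (step 3 is a one-step side branch).
Longest linear sequence: 7 steps (1 → 3 → 4 → 8 → 9 → 11 → 12 → 13).

Steps most likely to fail

1. Step 6. The oxidative cyclisation may instead bond the acyl carbon to the methylidene terminus, hydrogen may be delivered 1,2, some Z-alkene may form, or a cobalt hydride may walk a skipped alkene into conjugation. The fallback replaces the hydroacylation by stepwise umpolung; it sets out from dithiane 8 and returns at diketone 11. Iron-catalysed 1,4-hydroboration of the diene of 8 with pinacolborane (FeCl2 with an N-aryl 2-iminopyridine ligand, activated by Mg, Et2O, rt) is known to put boron on the unsubstituted terminus of 2-alkyl dienes with E geometry. It should give the (2E,6E,10E)-allyl pinacolboronate F1, provided the catalyst tolerates the thioacetal. Oxidation with NaBO3·4H2O in aqueous THF should give the farnesol-type primary allylic alcohol F2, and PBr3 in Et2O at −10 °C the allylic bromide F3. Separately, 10 with propane-1,3-dithiol and BF3·OEt2 gives 2-(furan-3-yl)-1,3-dithiane F4. This is deprotonated with n-BuLi in THF at −78 °C to 2-lithio-2-(furan-3-yl)-1,3-dithiane F5 and alkylated with F3 to the bis-dithiane F6. MeI and CaCO3 in aqueous MeCN then free both ketones and deliver 11.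

2. Step 7. The amine or the ruthenium amide may move the C3=C4 alkene into conjugation with the furyl ketone, facial discrimination may be incomplete, or the dialkyl ketone may be slowly reduced. The configuration of 12 should in any case be confirmed by Mosher ester analysis. The fallback keeps the isovaleryl ketone masked and uses a non-basic, reagent-controlled borane reduction; it sets out from dithiane 8 and returns at carbinol 12. Dithiane 8 is submitted to the conditions of step 6 with 10, which should give the furyl ketone dithiane F7; tolerance of the cobalt catalyst for the thioacetal would have to be checked first. Corey–Bakshi–Shibata reduction with (R)-2-methyl-CBS-oxazaborolidine and catecholborane in toluene at −78 °C, with the furyl group acting as the large substituent, should give the (S)-carbinol dithiane F8. MeI and CaCO3 in aqueous MeCN then unmask the ketone to give 12.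

3. Step 1. The ene oxidation may compete at the internal trisubstituted alkene or at the CH2 next to the diene, over-oxidation may run ahead, and the diene may be eroded at higher conversion. The fallback replaces C–H oxidation by terminal degradation and Wittig rebuilding; it sets out from 1 and returns at alcohol 3. NBS in aqueous THF at 0 °C should give the terminal bromohydrin F9, and K2CO3 in MeOH closes it to the terminal epoxide F10. HIO4·2H2O in aqueous THF cleaves this to the trisnor aldehyde F11. The stabilised ylide Ph3P=C(CH3)CO2Et in CH2Cl2 should give the E-configured ethyl enoate F12, and i-Bu2AlH in CH2Cl2 at −78 °C reduces it to 3.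

Further compounds
F1 | step 6 | 2-[(2E,6E,10E)-3,7,11-trimethyl-12-[2-(2-methylpropyl)-1,3-dithian-2-yl]dodeca-2,6,10-trien-1-yl]-4,4,5,5-tetramethyl-1,3,2-dioxaborolane | CC1(C)OB(C/C=C(\C)CC/C=C(\C)CC/C=C(\C)CC2(CC(C)C)SCCCS2)OC1(C)C
F2 | step 6 | (2E,6E,10E)-3,7,11-trimethyl-12-[2-(2-methylpropyl)-1,3-dithian-2-yl]dodeca-2,6,10-trien-1-ol | OC/C=C(\C)CC/C=C(\C)CC/C=C(\C)CC1(CC(C)C)SCCCS1
F3 | step 6 | 2-[(2E,6E,10E)-12-bromo-2,6,10-trimethyldodeca-2,6,10-trien-1-yl]-2-(2-methylpropyl)-1,3-dithiane | BrC/C=C(\C)CC/C=C(\C)CC/C=C(\C)CC1(CC(C)C)SCCCS1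
F4 | step 6 | 2-(furan-3-yl)-1,3-dithiane | C1(c2ccoc2)SCCCS1
F5 | step 6 | 2-lithio-2-(furan-3-yl)-1,3-dithiane | [Li]C1(c2ccoc2)SCCCS1
F6 | step 6 | 2-(furan-3-yl)-2-[(2E,6E,10E)-3,7,11-trimethyl-12-[2-(2-methylpropyl)-1,3-dithian-2-yl]dodeca-2,6,10-trien-1-yl]-1,3-dithiane | C1(c2ccoc2)(C/C=C(\C)CC/C=C(\C)CC/C=C(\C)CC3(CC(C)C)SCCCS3)SCCCS1
F7 | step 7 | (3E,7E,11E)-1-(furan-3-yl)-4,8,12-trimethyl-13-[2-(2-methylpropyl)-1,3-dithian-2-yl]trideca-3,7,11-trien-1-one | O=C(C/C=C(\C)CC/C=C(\C)CC/C=C(\C)CC1(CC(C)C)SCCCS1)c1ccoc1
F8 | step 7 | (1S,3E,7E,11E)-1-(furan-3-yl)-4,8,12-trimethyl-13-[2-(2-methylpropyl)-1,3-dithian-2-yl]trideca-3,7,11-trien-1-ol | O[C@@H](C/C=C(\C)CC/C=C(\C)CC/C=C(\C)CC1(CC(C)C)SCCCS1)c1ccoc1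
F9 | step 1 | (6E)-3-bromo-2,6-dimethyl-10-methylidenedodeca-6,11-dien-2-ol (racemic) | C=CC(=C)CC/C=C(\C)CCC(Br)C(C)(C)O
F10 | step 1 | 2,2-dimethyl-3-[(3E)-3-methyl-7-methylidenenona-3,8-dien-1-yl]oxirane (racemic) | C=CC(=C)CC/C=C(\C)CCC1OC1(C)C
F11 | step 1 | (4E)-4-methyl-8-methylidenedeca-4,9-dienal | C=CC(=C)CC/C=C(\C)CCC=O
F12 | step 1 | ethyl (2E,6E)-2,6-dimethyl-10-methylidenedodeca-2,6,11-trienoate | C=CC(=C)CC/C=C(\C)CC/C=C(\C)C(=O)OCC
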